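**Strategy.** Everything rests on opening the dihydropyran ring of the chroman at C4–C4a and O1–C2: the target becomes 4-methoxy-2-methylphenol plus a cis-dimethylhydrindenone whose enone β-carbon carries a 2-methylidenebut-3-enyl (isoprenyl) chain. The key step exploits that C2 with its methyl, C3 and C4 of the pyran ring are a hidden isoprene unit. A chiral Brønsted acid should turn the diene into an allyl cation, alkylate the phenol ortho carbon (C4–C4a), then close the ring by capture of the tertiary C2 cation by the phenol oxygen (O1–C2), setting C2 in the same operation. The hydrindenone comes from an auxiliary-controlled Robinson annulation, cuprate addition and an oxidative carbonyl transposition.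

Key step: step 10

Remark: the SMILES is taken as drawn, i.e. 2S at the chroman carbon and a cis (3aS,7aS) ring fusion; chroman atoms are numbered O1, C2, C3, C4, C4a, C8a.

**Step 1**
Reactants: 1 2-methylcyclopentan-1-one; 2 (S)-1-phenylethylamine; 3 but-3-en-2-one
Product: 6 (R)-2-methyl-2-(3-oxobutyl)cyclopentan-1-one, via chiral imine 4 (not isolated), via Michael adduct imine 5 (not isolated)
Conditions: 1 + 2, toluene, reflux (Dean–Stark); then 3, THF, 25 °C; then 10% aq AcOH, 25 °C
Reagents that add atoms: water, O
Why: Chiral-imine Michael addition (deracemising alkylation of an α-substituted ketone), in which the more substituted secondary enamine tautomer of 4 should add to the enone through a compact aza-ene-like transition state on the face away from the phenyl group, setting the quaternary (R) centre before hydrolysis releases the auxiliary.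

**Step 2**
Reactants: 6
Product: 7 (R)-7a-methyl-1,2,3,6,7,7a-hexahydro-5H-inden-5-one
Conditions: KOH, MeOH, reflux
Reagents that add atoms: none
Why: Intramolecular aldol condensation completes the Robinson annulation, and the quaternary centre cannot enolise and is retained.

**Step 3**
Reactants: 7
Product: 8 (7aR)-7a-methyl-6-(2-methylprop-2-en-1-yl)-1,2,3,6,7,7a-hexahydro-5H-inden-5-one (both C6 epimers)
Conditions: LiN(iPr)2, THF, −78 °C; 3-bromo-2-methylprop-1-ene, −78 to 0 °C
Reagents that add atoms: 3-bromo-2-methylprop-1-ene, C=C(C)CBr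
Why: Kinetic deprotonation gives the cross-conjugated α'-enolate, which is alkylated at C6 by the allylic bromide (enolate alkylation); the new C6 centre is left as a mixture because it becomes sp2 in step 6.

**Step 4**
Reactants: 8
Product: 9 (3aS,7aR)-3a,7a-dimethyl-6-(2-methylprop-2-en-1-yl)octahydro-5H-inden-5-one (cis ring fusion, both C6 epimers)
Conditions: Me2CuLi, Et2O, −20 to 0 °C
Reagents that add atoms: lithium dimethylcuprate, [Li+].C[Cu-]C
Why: Gilman cuprate conjugate addition to the β,β-disubstituted enone should deliver methyl to C3a so as to give the cis-fused hydrindanone, the strongly preferred ring fusion for this bicycle, which places the two angular methyls cis and sets C3a as S.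

**Step 5**
Reactants: 9
Product: 10 (3aS,7aR)-6-(2-hydroxy-2-methylpropyl)-3a,7a-dimethyloctahydro-5H-inden-5-one (both C6 epimers)
Conditions: Co(acac)2 (cat.), PhSiH3, O2 (1 atm), THF, 25 °C
Reagents that add atoms: dioxygen, O=O
Why: Mukaiyama hydration, in which cobalt hydride hydrogen-atom transfer to the 1,1-disubstituted alkene, O2 capture of the tertiary radical and in situ reduction should give the Markovnikov tertiary alcohol while the saturated ketone is untouched.

**Step 6**
Reactants: 10
Product: 11 (3aS,7aR)-6-(2-hydroxy-2-methylpropyl)-3a,7a-dimethyl-1,2,3,3a,4,7a-hexahydro-5H-inden-5-one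
Conditions: 2-iodoxybenzoic acid (IBX), DMSO/fluorobenzene, 70 °C
Reagents that add atoms: none
Why: IBX dehydrogenation of a ketone through its enol; within the ring only C6–C7 can be desaturated because C3a bears no hydrogen, so the α-branched enone should result with both quaternary centres unaffected.

**Step 7**
Reactants: 11
Product: 12 (3aS,7aR)-6-(2-hydroxy-2-methylpropyl)-3a,7a-dimethyl-5-(prop-2-yn-1-yl)-2,3,3a,4,5,7a-hexahydro-1H-inden-5-ol (C5 epimers)
Conditions: 3-bromoprop-1-yne, Zn, THF/sat. aq NH4Cl, 0 to 25 °C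
Reagents that add atoms: 3-bromoprop-1-yne, C#CCBr
Why: Barbier propargylation, in which the allenylzinc species adds 1,2 to the ketone by an SE2' path to give the homopropargylic tertiary alcohol and tolerates the free hydroxyl; the carbinol configuration is irrelevant because C5 becomes sp2 in step 9.

**Step 8**
Reactants: 12
Product: 13 (3aS,7aR)-6-(2-hydroxy-2-methylpropyl)-3a,7a-dimethyl-5-(2-methylidenebut-3-en-1-yl)-2,3,3a,4,5,7a-hexahydro-1H-inden-5-ol (C5 epimers)
Conditions: ethylene (1 atm), second-generation Grubbs catalyst RuCl2(=CHPh)(PCy3)(H2IMes) (5 mol%), CH2Cl2, 25 to 40 °C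
Reagents that add atoms: ethylene, C=C
Why: Cross enyne metathesis of the terminal alkyne with ethylene should give the 2-substituted buta-1,3-diene, the trisubstituted ring alkene being too hindered to engage the ruthenium carbene.

**Step 9**
Reactants: 13
Product: 14 (3aS,7aS)-5-(2-hydroxy-2-methylpropyl)-3a,7a-dimethyl-6-(2-methylidenebut-3-en-1-yl)-1,2,3,3a,7,7a-hexahydro-4H-inden-4-one
Conditions: pyridinium chlorochromate (C5H5NH)[CrO3Cl], 4 Å molecular sieves, CH2Cl2, 25 °C
Reagents that add atoms: pyridinium chlorochromate, [O-][Cr](=O)(=O)Cl.c1cc[nH+]cc1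
Why: Babler–Dauben oxidative transposition, in which the chromate ester of the tertiary allylic alcohol undergoes a [3,3] shift to the secondary allylic chromate that is oxidised to the tetrasubstituted enone, while the non-allylic tertiary alcohol cannot be oxidised.

**Step 10**
Reactants: 14; 15 4-methoxy-2-methylphenol
Product: 17 (3aS,7aS)-5-(2-hydroxy-2-methylpropyl)-6-{[(2S)-6-methoxy-2,8-dimethyl-3,4-dihydro-2H-chromen-2-yl]methyl}-3a,7a-dimethyl-1,2,3,3a,7,7a-hexahydro-4H-inden-4-one, via ortho-allylated phenol 16 (not isolated)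
Conditions: 15 (3 equiv), chiral imidodiphosphorimidate Brønsted acid (IDPi, 5 mol%), cyclohexane/CHCl3, 0 to 25 °C
Reagents that add atoms: none
Why: Proposed new method: the chiral acid should protonate the terminal methylidene carbon of the diene of 14 to a 1,1-disubstituted allyl cation paired with the chiral anion, the free ortho carbon of 15 attacks its unhindered primary terminus (C4–C4a, giving 16), and reprotonation of the new trisubstituted alkene at C3 gives the tertiary C2 cation that the phenol oxygen captures (O1–C2). The closest known reaction types are the acid- or AgOTf-catalysed annulation of phenols with isoprene-type dienes to 2,2-disubstituted chromans and the asymmetric hydroalkoxylation of alkenes by confined chiral Brønsted acids; a catalyst-controlled version with a phenol nucleophile has not been shown. The dihydropyran ring closes in a 6-endo-trig (Markovnikov) mode. The new C2 stereocentre is set by the chiral counter-anion, since the ring stereocentres are too remote to bias the planar cation, and the catalyst enantiomer is chosen to give 2S. The step needs alkylation ortho to the hydroxyl and not ortho to the methoxy group, which hydrogen bonding of the phenol OH to the anion and the fact that only this adduct can cyclise should secure, and it needs the acid to spare the tertiary alcohol, which the much easier protonation of a conjugated diene should allow. If the skipped diene first slips into conjugation with the enone, the resulting trienone should converge on 17 by 1,8-Friedel–Crafts and 1,6-oxa-Michael addition.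

**Compound list**

1 | 2-methylcyclopentan-1-one (racemic) | CC1CCCC1=O | starting material
2 | (S)-1-phenylethylamine | C[C@H](N)c1ccccc1 | starting material
3 | but-3-en-2-one (methyl vinyl ketone) | CC(=O)C=C | starting material
4 | 2-methyl-N-[(1S)-1-phenylethyl]cyclopentan-1-imine (in equilibrium with its secondary enamine) | C[C@H](N=C1CCCC1C)c1ccccc1 | intermediate
5 | 4-[(1R)-1-methyl-2-{[(1S)-1-phenylethyl]imino}cyclopentyl]butan-2-one | C[C@H](N=C1CCC[C@]1(C)CCC(C)=O)c1ccccc1 | intermediate
6 | (R)-2-methyl-2-(3-oxobutyl)cyclopentan-1-one | CC(=O)CC[C@@]1(C)CCCC1=O | intermediate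
7 | (R)-7a-methyl-1,2,3,6,7,7a-hexahydro-5H-inden-5-one | O=C1CC[C@@]2(C)CCCC2=C1 | intermediate
8 | (7aR)-7a-methyl-6-(2-methylprop-2-en-1-yl)-1,2,3,6,7,7a-hexahydro-5H-inden-5-one, C6 epimers | O=C1C(CC(C)=C)C[C@@]2(C)CCCC2=C1 | intermediate
9 | (3aS,7aR)-3a,7a-dimethyl-6-(2-methylprop-2-en-1-yl)octahydro-5H-inden-5-one, cis-fused, C6 epimers | O=C1C(CC(C)=C)C[C@@]2(C)CCC[C@@]2(C)C1 | intermediate
10 | (3aS,7aR)-6-(2-hydroxy-2-methylpropyl)-3a,7a-dimethyloctahydro-5H-inden-5-one, cis-fused, C6 epimers | O=C1C(CC(C)(C)O)C[C@@]2(C)CCC[C@@]2(C)C1 | intermediate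
11 | (3aS,7aR)-6-(2-hydroxy-2-methylpropyl)-3a,7a-dimethyl-1,2,3,3a,4,7a-hexahydro-5H-inden-5-one | O=C1C(CC(C)(C)O)=C[C@@]2(C)CCC[C@@]2(C)C1 | intermediate
12 | (3aS,7aR)-6-(2-hydroxy-2-methylpropyl)-3a,7a-dimethyl-5-(prop-2-yn-1-yl)-2,3,3a,4,5,7a-hexahydro-1H-inden-5-ol, C5 epimers | C#CCC1(O)C(CC(C)(C)O)=C[C@@]2(C)CCC[C@@]2(C)C1 | intermediate
13 | (3aS,7aR)-6-(2-hydroxy-2-methylpropyl)-3a,7a-dimethyl-5-(2-methylidenebut-3-en-1-yl)-2,3,3a,4,5,7a-hexahydro-1H-inden-5-ol, C5 epimers | C=CC(=C)CC1(O)C(CC(C)(C)O)=C[C@@]2(C)CCC[C@@]2(C)C1 | intermediate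
14 | (3aS,7aS)-5-(2-hydroxy-2-methylpropyl)-3a,7a-dimethyl-6-(2-methylidenebut-3-en-1-yl)-1,2,3,3a,7,7a-hexahydro-4H-inden-4-one | C=CC(=C)CC1=C(CC(C)(C)O)C(=O)[C@@]2(C)CCC[C@@]2(C)C1 | intermediate
15 | 4-methoxy-2-methylphenol | COc1ccc(O)c(C)c1 | starting material
16 | (3aS,7aS)-6-[4-(2-hydroxy-5-methoxy-3-methylphenyl)-2-methylbut-2-en-1-yl]-5-(2-hydroxy-2-methylpropyl)-3a,7a-dimethyl-1,2,3,3a,7,7a-hexahydro-4H-inden-4-one, E/Z mixture | COc1cc(C)c(O)c(CC=C(C)CC2=C(CC(C)(C)O)C(=O)[C@@]3(C)CCC[C@@]3(C)C2)c1 | intermediate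
17 | (3aS,7aS)-5-(2-hydroxy-2-methylpropyl)-6-{[(2S)-6-methoxy-2,8-dimethyl-3,4-dihydro-2H-chromen-2-yl]methyl}-3a,7a-dimethyl-1,2,3,3a,7,7a-hexahydro-4H-inden-4-one (CNP0224132.2) | COc1cc(C)c2c(c1)CC[C@@](C)(CC1=C(CC(C)(C)O)C(=O)[C@@]3(C)CCC[C@@]3(C)C1)O2 | target

**Count.** Total steps: 10. Longest linear sequence: 10 steps (1 to 17).

**Steps most likely to fail**

1. Step 10 (labelled). What may go wrong: ion pairing with the chiral anion may fail to differentiate the two faces of the tertiary C2 cation, alkylation may occur ortho to the methoxy group, or the acid may ionise the tertiary alcohol or oligomerise the diene, so that the chroman forms without control or not at all. The fallback uses known reactions only, sets out from 12 and comes back at 17. Zirconium-catalysed methylalumination of the alkyne of 12 (Me3Al, Cp2ZrCl2, CH2Cl2; then (CH2O)n) should give the (E)-allylic alcohol F1. Its primary hydroxyl is converted into the methyl carbonate F2 (ClCO2Me, pyridine, 0 °C). Phenol 15 is brominated ortho to the hydroxyl (N-bromosuccinimide, CH2Cl2, 0 °C) to 2-bromo-4-methoxy-6-methylphenol F3. Tsuji–Trost asymmetric O-allylation of F3 with F2 (Pd2(dba)3·CHCl3, one enantiomer of N,N'-(cyclohexane-1,2-diyl)bis[2-(diphenylphosphino)benzamide], CH2Cl2) at the more substituted allyl terminus should set C2 by ligand control in the tertiary aryl allyl ether F4. Hydroboration of its vinyl group with 9-BBN gives the alkylborane F5, and intramolecular B-alkyl Suzuki–Miyaura coupling (Pd(dppf)Cl2, K3PO4, THF/DMF/H2O, 60 °C) forms the C4–C4a bond and gives the chroman carbinol F6. The Babler–Dauben oxidation of step 9 applied to F6 returns 17.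

2. Step 9. What may go wrong: under the acidic chromium conditions the allylic cation or chromate may be intercepted by the side-chain tertiary hydroxyl (cyclic ether formation), or the 1,3-diene may oligomerise before the [3,3] shift and oxidation occur. The fallback sets out from 13 and comes back at 14 and separates the two events under neutral conditions. A rhenium-oxo catalysed 1,3-transposition of the tertiary allylic alcohol (Ph3SiOReO3, Et2O, −50 to 0 °C), driven by formation of the tetrasubstituted alkene, gives the secondary allylic alcohol F7. Dess–Martin oxidation (CH2Cl2, NaHCO3, 0 °C) then gives 14.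

3. Step 6. What may go wrong: enolisation may occur away from the branched α-carbon, or oxidation may run into the side chain or beyond the enone. The fallback sets out from 10 and comes back at 11 through a Saegusa–Ito sequence. Thermodynamic silylation (Me3SiCl, NaI, Et3N, MeCN) gives the more substituted silyl enol ether F8, in which the side-chain hydroxyl is silylated as well. Pd(OAc)2 in MeCN then effects β-hydride elimination from the palladium enolate, and a mild acidic work-up frees the tertiary hydroxyl to return 11.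

**Further compounds**

F1 | step 10 | (3aS,7aR)-5-[(2E)-4-hydroxy-2-methylbut-2-en-1-yl]-6-(2-hydroxy-2-methylpropyl)-3a,7a-dimethyl-2,3,3a,4,5,7a-hexahydro-1H-inden-5-ol, C5 epimers | OC/C=C(\C)CC1(O)C(CC(C)(C)O)=C[C@@]2(C)CCC[C@@]2(C)C1
F2 | step 10 | (2E)-4-[(3aS,7aR)-5-hydroxy-6-(2-hydroxy-2-methylpropyl)-3a,7a-dimethyl-2,3,3a,4,5,7a-hexahydro-1H-inden-5-yl]-3-methylbut-2-en-1-yl methyl carbonate | COC(=O)OC/C=C(\C)CC1(O)C(CC(C)(C)O)=C[C@@]2(C)CCC[C@@]2(C)C1
F3 | step 10 | 2-bromo-4-methoxy-6-methylphenol | COc1cc(C)c(O)c(Br)c1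
F4 | step 10 | (3aS,7aR)-5-[(2R)-2-(2-bromo-4-methoxy-6-methylphenoxy)-2-methylbut-3-en-1-yl]-6-(2-hydroxy-2-methylpropyl)-3a,7a-dimethyl-2,3,3a,4,5,7a-hexahydro-1H-inden-5-ol | COc1cc(C)c(O[C@@](C)(C=C)CC2(O)C(CC(C)(C)O)=C[C@@]3(C)CCC[C@@]3(C)C2)c(Br)c1
F5 | step 10 | B-alkyl-9-borabicyclo[3.3.1]nonane from hydroboration of the vinyl group of F4 (boron on the terminal carbon) | COc1cc(C)c(O[C@@](C)(CCB2C3CCCC2CCC3)CC2(O)C(CC(C)(C)O)=C[C@@]3(C)CCC[C@@]3(C)C2)c(Br)c1
F6 | step 10 | (3aS,7aR)-6-(2-hydroxy-2-methylpropyl)-5-{[(2S)-6-methoxy-2,8-dimethyl-3,4-dihydro-2H-chromen-2-yl]methyl}-3a,7a-dimethyl-2,3,3a,4,5,7a-hexahydro-1H-inden-5-ol | COc1cc(C)c2c(c1)CC[C@@](C)(CC1(O)C(CC(C)(C)O)=C[C@@]3(C)CCC[C@@]3(C)C1)O2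
F7 | step 9 | (3aS,7aS)-5-(2-hydroxy-2-methylpropyl)-3a,7a-dimethyl-6-(2-methylidenebut-3-en-1-yl)-2,3,3a,4,7,7a-hexahydro-1H-inden-4-ol, C4 epimers | C=CC(=C)CC1=C(CC(C)(C)O)C(O)[C@@]2(C)CCC[C@@]2(C)C1
F8 | step 6 | (3aS,7aR)-3a,7a-dimethyl-6-[2-methyl-2-(trimethylsilyloxy)propyl]-5-(trimethylsilyloxy)-2,3,3a,4,7,7a-hexahydro-1H-indene | C[Si](C)(C)OC1=C(CC(C)(C)O[Si](C)(C)C)C[C@@]2(C)CCC[C@@]2(C)C1
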